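The easy entry comes first: partner has one way out, a first-order step to second intermediate, so its line of the books needs no other species.

| setting | south-east | east | north | north-west |
|---|---|---|---|---|
| starting material | 1.5 M | 1.5 M | 1.5 M | 1.5 M |
| partner | 1.95 M | 1.95 M | 1.95 M | 1.95 M |
| temperature | 80 °C | 100 °C | 120 °C | 60 °C |
| time | 40 h | 40 h | 40 h | 40 h |

- the best flask by amount of target, in percent of the starting material charged; "all alike" if 1.5 percentage points covers them all (south-east / east / north / north-west / all alike)
- amount of target at the end, in percent of the starting material charged, south-east
- amount of target at the end, in percent of the starting material charged, east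
- amount of target at the end, in percent of the starting material charged, north
- amount of target at the end, in percent of the starting material charged, north-west

- a doubled species enters its step squared and goes two at a time
- all constants are for 80 °C and move with temperature by the activation energies and enthalpies

    starting material ⇌ open intermediate (K1 = 2.7, k1 = 0.0119 h⁻¹, Ea1 = 129 kJ mol⁻¹, ΔH1 = 8.00 kJ mol⁻¹)
    second intermediate → side product A (k2 = 0.00846 h⁻¹, Ea2 = 128 kJ mol⁻¹)
    2 second intermediate → homo product (k3 = 0.00202 M⁻¹ h⁻¹, Ea3 = 104 kJ mol⁻¹)
    open intermediate + second intermediate ⇌ target (K4 = 3.42 M⁻¹, k4 = 0.0306 M⁻¹ h⁻¹, Ea4 = 95.0 kJ mol⁻¹, ΔH4 = −12.0 kJ mol⁻¹)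
    starting material + second intermediate → side product B (k5 = 0.00652 M⁻¹ h⁻¹, Ea5 = 89.0 kJ mol⁻¹)
    partner → second intermediate (k6 = 0.00967 h⁻¹, Ea6 = 122 kJ mol⁻¹)
    (constants at 80 °C)

I keep the ledger on partner in east, at 100 °C. Its feed constant there is 0.0897 h⁻¹. The second intermediate it makes reaches a fork: it goes to side product A with the loss constant 0.0875 h⁻¹, or it joins open intermediate to give target, pseudo-first-order with the joining constant 0.173 M⁻¹ h⁻¹ times c(open intermediate). For that concentration I take a ceiling: the starting charge split by the opening equilibrium constant 3.12, which gives 1.14 M. My zero of the scale is the even fork, an escape share of 0.5.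

escape share = loss / (loss + joining × c(open intermediate)) = 30.8%

East stands below the even fork. But target also falls back, with the constant 0.0631 h⁻¹, and each second intermediate freed meets the same fork.

drain = falling-back constant × escape share = 0.0194 h⁻¹

This drain constant, the falling-back constant times the escape share, is what I carry. Booking standing second intermediate, homo product and side product B at nothing, the share that does not escape enters target:

c(target) = entering share × partner charge × feed / (feed − drain) × (exp(−drain × time) − exp(−feed × time))

The books of east at 40 h then close like this:

left in partner: 0.0540 M
in target: 0.745 M, which is 49.7% of the starting charge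
past the fork to side product A: 1.15 M

The ceiling takes nothing off for open intermediate bound in target, and the books leave out homo product and side product B, so I read that figure as high. In north, at 120 °C, the same lines give a feed of 0.663 h⁻¹, an escape share of 42.5%, a drain of 0.155 h⁻¹ and target at 0.197%. In south-east the life of partner, 103 h, is longer than the time given, so I expect little target there and in colder north-west, and I put no figure on these two flasks. I commit to east over north.

The forecast names east, with 5.9% for south-east, 27% for east, 0.13% for north and 0.0116% for north-west, and says of north: “It then drains by reversal”.

The simulation gives east as best, with 5.67% in south-east, 27.3% in east, 0.146% in north and 0.0115% in north-west.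

My east figure stands above the result; at 40.0 h open intermediate in east holds 47.0% of the charge, 0.706 M, under my ceiling. Target in north ends low mainly through its falling back: with that step struck out, north holds 50.1% rather than 0.146%. The drain constant shows the same in time: over 40 h it counts 6.20 lifetimes of target in north and 0.776 in east.

The neighbour is east left until 6.0 d. From 27.3% at 40 h, the drain constant 0.0194 h⁻¹ gives 3.63%, and the simulation gives 3.41%.

All constants were chosen freely; the result is computed.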